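C7 and C7' are the two ArCH–O carbons, C8 the ring-fusion C–OH, C8' the ring-fusion CH, and C9 and C9' the OCH2 groups on C8 and C8'. Ring A is O, C7, C8, C8', C9'. Ring B is O, C7', C8', C8, C9.
Feature used: C8 lies between C9 and the endo-aryl carbon C7 (aryl cis to C9, trans to 8-OH, the acid-sensitive epimer). With C9 raised to a lactone C=O, C8 serves first as a carbene carbon (C7–C8 bond) and later as an enolate carbon (C8–O bond).
Disconnections: C9H2 from the lactone C=O, C8–OH from enolate oxidation, C7–C8 from rhodium carbene 1,5 C–H insertion of an α-diazo lactone into a veratryl ether on C9', C9'–O–CH2Ar from imidate benzylation, and C7'–C8' from an Evans syn aldol of a succinyl imide with veratraldehyde.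
Ring order: ring B closes first (lactonisation after the aldol) and ring A second (C–H insertion). C9 of ring B is deoxygenated last, once the hydroxyl is in place.

Key step: step 10

Assumption: 17 (at C8) and 23 (at C9) are drawn with that centre undefined, because it is stereochemically labile and is erased in the next step. Ar = 3,4-dimethoxyphenyl.

Step 1
Reactants: 1 (R)-4-benzyl-2-oxazolidinone; 2 methyl 4-chloro-4-oxobutanoate
Product: 4 methyl 4-[(4R)-4-benzyl-2-oxooxazolidin-3-yl]-4-oxobutanoate, via N-lithio oxazolidinone 3 (not isolated)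
Conditions: n-BuLi, THF, −78 °C; then 2, −78 → 0 °C
Reagents that add atoms: none
Why: N-acylation of the lithiated carbamate by the acid chloride is fast at low temperature, spares the far less electrophilic methyl ester and leaves the auxiliary stereocentre untouched.

Step 2
Reactants: 4 methyl 4-[(4R)-4-benzyl-2-oxooxazolidin-3-yl]-4-oxobutanoate; 5 3,4-dimethoxybenzaldehyde
Product: 8 methyl (3R)-4-[(4R)-4-benzyl-2-oxooxazolidin-3-yl]-3-[(R)-(3,4-dimethoxyphenyl)(hydroxy)methyl]-4-oxobutanoate (syn aldol), via Z-dibutylboron enolate 6 (not isolated), via dibutylboron aldolate 7 (not isolated)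
Conditions: Bu2BOTf, Et3N, CH2Cl2, 0 °C; 5, −78 → 0 °C; H2O2, MeOH, pH 7 buffer, 0 °C
Reagents that add atoms: none
Why: In this Evans syn aldol, soft enolisation takes place only at the boron-activated imide (not at the ester) to give the Z-enolate, which adds through a Zimmerman–Traxler chair on the face away from the benzyl group of the (R)-auxiliary and so sets C8' (R) and C7' (R) in a syn relationship.

Step 3
Reactants: 8 syn aldol adduct
Product: 9 (4R)-4-benzyl-3-[(2R,3R)-2-(3,4-dimethoxyphenyl)-5-oxotetrahydrofuran-3-carbonyl]oxazolidin-2-one (trans lactone)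
Conditions: PPTS (cat.), toluene, 60 °C
Reagents that add atoms: none
Why: Mild acid-catalysed lactonisation (5-exo-trig attack of the C7' hydroxyl on the methyl ester) closes ring B, and the syn aldol pattern becomes the trans aryl/acyl lactone without either stereocentre being touched.

Step 4
Reactants: 9 trans lactone imide
Product: 11 (2R,3R)-2-(3,4-dimethoxyphenyl)-5-oxotetrahydrofuran-3-carboxylic acid, via peroxy acid 10 (not isolated)
Conditions: LiOH, H2O2, THF–H2O, 0 °C; Na2SO3; HCl to pH 2
Reagents that add atoms: hydrogen peroxide, OO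
Why: In this hydroperoxide cleavage of the Evans imide, the small and highly nucleophilic LiOOH attacks the exocyclic acyl carbon, sulfite reduces the peracid, and any ring B opened on the way recloses on acidification because only the γ-lactone is accessible.

Step 5
Reactants: 11 lactone acid
Product: 12 (4S,5R)-5-(3,4-dimethoxyphenyl)-4-(hydroxymethyl)dihydrofuran-2(3H)-one
Conditions: BH3·SMe2, THF, 0 °C → rt; MeOH
Reagents that add atoms: none
Why: Borane reduces the free carboxylic acid through an acyloxyborane much faster than it reduces the lactone, and the non-basic medium prevents acyl migration from the C7' oxygen to the new C9' hydroxyl.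

Step 6
Reactants: 13 3,4-dimethoxybenzyl alcohol
Product: 14 3,4-dimethoxybenzyl 2,2,2-trichloroacetimidate
Conditions: Cl3CCN, DBU (cat.), CH2Cl2, 0 °C; used at once
Reagents that add atoms: trichloroacetonitrile, N#CC(Cl)(Cl)Cl
Why: Base-catalysed addition of the alcohol to the electron-poor nitrile is the standard imidate preparation, and the product is used fresh because electron-rich benzyl imidates rearrange to the amide on storage.

Step 7
Reactants: 12 hydroxymethyl lactone; 14 3,4-dimethoxybenzyl trichloroacetimidate
Product: 15 (4S,5R)-5-(3,4-dimethoxyphenyl)-4-{[(3,4-dimethoxybenzyl)oxy]methyl}dihydrofuran-2(3H)-one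
Conditions: PPTS (cat.), CH2Cl2, 0 °C → rt
Reagents that add atoms: none
Why: In this acid-catalysed trichloroacetimidate benzylation, the protonated imidate passes the stabilised veratryl group to the primary hydroxyl without any alkoxide being formed, so ring B cannot translactonise and no stereocentre is involved.

Step 8
Reactants: 15 veratryl ether lactone
Product: 17 (4S,5R)-5-(3,4-dimethoxyphenyl)-4-{[(3,4-dimethoxybenzyl)oxy]methyl}-3-(trifluoroacetyl)dihydrofuran-2(3H)-one (C3 enolisable), via lithium enolate 16 (not isolated)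
Conditions: LiN(SiMe3)2, THF, −78 °C; CF3CO2CH2CF3, −78 °C; dilute HCl work-up, crude product carried on
Reagents that add atoms: 2,2,2-trifluoroethyl trifluoroacetate, O=C(OCC(F)(F)F)C(F)(F)F
Why: Claisen-type C-acylation of the lactone enolate with the activated trifluoroacetate makes C8 acidic enough for diazo transfer, the enolate carries no β leaving group, and C8' and C7' are not affected.

Step 9
Reactants: 17 α-trifluoroacetyl lactone
Product: 18 (4S,5R)-3-diazo-5-(3,4-dimethoxyphenyl)-4-{[(3,4-dimethoxybenzyl)oxy]methyl}dihydrofuran-2(3H)-one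
Conditions: 4-acetamidobenzenesulfonyl azide, Et3N, H2O (1 equiv.), MeCN, rt
Reagents that add atoms: 4-acetamidobenzenesulfonyl azide, CC(=O)Nc1ccc(cc1)S(=O)(=O)N=[N+]=[N-]
Why: In this detrifluoroacetylative Regitz diazo transfer, the stabilised enolate of 17 attacks the terminal azide nitrogen and the adduct collapses with migration of the trifluoroacetyl group to the sulfonamide nitrogen, leaving N2 on C8.

Step 10
Reactants: 18 α-diazo lactone
Product: 20 (3R,3aS,6S,6aR)-3,6-bis(3,4-dimethoxyphenyl)tetrahydro-1H,3H-furo[3,4-c]furan-1-one (lignan descriptors 7S,7'R,8R,8'S; C7 aryl endo; C7' aryl exo), via rhodium carbene 19 (not isolated)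
Conditions: Rh2(OAc)4 (2 mol %), CH2Cl2, reflux, slow addition of 18
Reagents that add atoms: none
Why: Rh2(OAc)4 (divalent rhodium) expels N2 from 18 to give the electrophilic carbene 19, whose carbon C8 takes up the C7–H bond in a concerted but asynchronous three-centre transition state, so that the C7–C8 and C8–H bonds form together. The closest known reaction type is the dirhodium-catalysed 1,5 C–H insertion of α-diazo-γ-butyrolactones and α-diazo esters into benzylic ether C–H bonds, which gives cis-2-aryl-3-acyl tetrahydrofurans. Ring A (O, C7, C8, C8', C9') closes by this 1,5 insertion onto ring B, and the short C8'–C9'–O tether reaches only one face of the carbene, so that H-8 ends up cis to H-8' (cis fusion). C7 is controlled by C8' through a chair-like array of C8, C8', C9', O, C7 and the migrating hydrogen in which the veratryl group lies pseudo-equatorial and away from the acetate ligands, which places it cis to C9 (endo), and since no free benzylic cation is formed it cannot relax to the exo epimer. The step needs site selectivity over 1,2-hydride migration from C8', oxonium ylide formation and attack on the arenes, and this is secured because C7–H is the only C–H bond that is both doubly activated (ether oxygen and electron-rich aryl) and in a 1,5 relationship to the carbene, while slow addition suppresses carbene dimers.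

Step 11
Reactants: 20 endo,exo-furofuranone
Product: 22 (3R,3aS,6R,6aS)-3,6-bis(3,4-dimethoxyphenyl)-6a-hydroxytetrahydro-1H,3H-furo[3,4-c]furan-1-one (lignan descriptors 7R,7'R,8S,8'S), via potassium enolate 21 (not isolated)
Conditions: KN(SiMe3)2, THF, −78 °C, brief; 2-(phenylsulfonyl)-3-phenyloxaziridine, −78 °C; AcOH quench at −78 °C
Reagents that add atoms: 2-(phenylsulfonyl)-3-phenyloxaziridine, O=S(=O)(c1ccccc1)N1OC1c1ccccc1
Why: In this Davis oxidation, the ring-fusion enolate 21 can accept oxygen only on its convex face because a trans-fused bicyclo[3.3.0] product is out of reach, so the hydroxyl takes the place of H-8 (cis to H-8', trans to the C7 aryl), while expulsion of the C7 oxygen should stay slow at −78 °C because that C–O bond lies near the enolate plane (the reverse of a 5-endo-trig closure).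

Step 12
Reactants: 22 bridgehead hydroxy furofuranone
Product: 23 C9 lactol of 22 (anomeric mixture, all other centres as in 22)
Conditions: i-Bu2AlH (2.2 equiv.), CH2Cl2, −78 °C; aq. potassium sodium tartrate
Reagents that add atoms: none
Why: The first equivalent of i-Bu2AlH forms the C8 aluminium alkoxide and the second adds once to the lactone carbonyl, and the tetrahedral aluminium hemiacetal survives at −78 °C, so the partial reduction stops at the lactol, whose new C9 centre is of no consequence.

Step 13
Reactants: 23 lactol
Product: 25 (7R,7'R,8R,8'S)-3,3',4,4'-tetramethoxy-7,9':7',9-diepoxylignan-8-ol (CNP0422369.4; 1-hydroxy-2-endo,6-exo-diaryl-3,7-dioxabicyclo[3.3.0]octane), via oxocarbenium ion 24 (not isolated)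
Conditions: Et3SiH (excess), BF3·OEt2, CH2Cl2, −78 °C; aq. NaHCO3 quench at −78 °C
Reagents that add atoms: none
Why: In this ionic hydrogenation of the lactol, BF3 ionises the anomeric C9–OH to 24 and Et3SiH traps it irreversibly, and the low temperature, the silane present from the start and the cold basic quench are meant to keep the benzylic C7–O and C7'–O bonds closed so that the endo aryl is retained, while C9 becomes a methylene and no stereocentre is created.

Compound list
1 | (R)-4-benzyl-2-oxazolidinone | O=C1N[C@H](Cc2ccccc2)CO1 | starting material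
2 | methyl 4-chloro-4-oxobutanoate | COC(=O)CCC(Cl)=O | starting material
3 | N-lithio (R)-4-benzyl-2-oxazolidinone | [Li]N1[C@H](Cc2ccccc2)COC1=O | intermediate
4 | methyl 4-[(4R)-4-benzyl-2-oxooxazolidin-3-yl]-4-oxobutanoate | COC(=O)CCC(=O)N1C(=O)OC[C@H]1Cc1ccccc1 | intermediate
5 | 3,4-dimethoxybenzaldehyde | COc1ccc(C=O)cc1OC | starting material
6 | Z-dibutylboron enolate of 4 | COC(=O)C/C=C(\OB(CCCC)CCCC)N1C(=O)OC[C@H]1Cc1ccccc1 | intermediate
7 | dibutylboron aldolate | COC(=O)C[C@@H](C(=O)N1C(=O)OC[C@H]1Cc1ccccc1)[C@@H](OB(CCCC)CCCC)c1ccc(OC)c(OC)c1 | intermediate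
8 | syn aldol adduct (C8' R, C7' R) | COC(=O)C[C@@H](C(=O)N1C(=O)OC[C@H]1Cc1ccccc1)[C@@H](O)c1ccc(OC)c(OC)c1 | intermediate
9 | trans γ-aryl β-acyl butyrolactone imide | O=C1C[C@@H](C(=O)N2C(=O)OC[C@H]2Cc2ccccc2)[C@H](c2ccc(OC)c(OC)c2)O1 | intermediate
10 | (2R,3R)-2-(3,4-dimethoxyphenyl)-5-oxotetrahydrofuran-3-carboperoxoic acid | O=C1C[C@@H](C(=O)OO)[C@H](c2ccc(OC)c(OC)c2)O1 | intermediate
11 | (2R,3R)-2-(3,4-dimethoxyphenyl)-5-oxotetrahydrofuran-3-carboxylic acid | O=C1C[C@@H](C(=O)O)[C@H](c2ccc(OC)c(OC)c2)O1 | intermediate
12 | (4S,5R)-5-(3,4-dimethoxyphenyl)-4-(hydroxymethyl)dihydrofuran-2(3H)-one | O=C1C[C@@H](CO)[C@H](c2ccc(OC)c(OC)c2)O1 | intermediate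
13 | 3,4-dimethoxybenzyl alcohol | COc1ccc(CO)cc1OC | starting material
14 | 3,4-dimethoxybenzyl 2,2,2-trichloroacetimidate | COc1ccc(COC(=N)C(Cl)(Cl)Cl)cc1OC | intermediate
15 | veratryl ether lactone (4S,5R) | O=C1C[C@@H](COCc2ccc(OC)c(OC)c2)[C@H](c2ccc(OC)c(OC)c2)O1 | intermediate
16 | lithium enolate of 15 | [Li]OC1=C[C@@H](COCc2ccc(OC)c(OC)c2)[C@H](c2ccc(OC)c(OC)c2)O1 | intermediate
17 | α-trifluoroacetyl lactone (C8 undefined, enolisable) | O=C1C(C(=O)C(F)(F)F)[C@@H](COCc2ccc(OC)c(OC)c2)[C@H](c2ccc(OC)c(OC)c2)O1 | intermediate
18 | α-diazo lactone (4S,5R) | O=C1C(=[N+]=[N-])[C@@H](COCc2ccc(OC)c(OC)c2)[C@H](c2ccc(OC)c(OC)c2)O1 | intermediate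
19 | C8 carbene bound to Rh2(OAc)4 (only the carbene-bearing rhodium drawn, acetates and second rhodium omitted) | O=C1C(=[Rh])[C@@H](COCc2ccc(OC)c(OC)c2)[C@H](c2ccc(OC)c(OC)c2)O1 | intermediate
20 | endo,exo-diaryl furofuranone (7S,7'R,8R,8'S) | COc1ccc([C@H]2OC[C@H]3[C@H](c4ccc(OC)c(OC)c4)OC(=O)[C@@H]23)cc1OC | intermediate
21 | ring-fusion potassium enolate of 20 | COc1ccc([C@H]2OC[C@H]3[C@H](c4ccc(OC)c(OC)c4)OC(O[K])=C23)cc1OC | intermediate
22 | bridgehead hydroxy furofuranone (7R,7'R,8S,8'S) | COc1ccc([C@H]2OC[C@H]3[C@H](c4ccc(OC)c(OC)c4)OC(=O)[C@@]23O)cc1OC | intermediate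
23 | C9 lactol (anomeric mixture) | COc1ccc([C@H]2OC[C@H]3[C@H](c4ccc(OC)c(OC)c4)OC(O)[C@@]23O)cc1OC | intermediate
24 | C9 oxocarbenium ion | COc1ccc([C@H]2OC[C@H]3[C@H](c4ccc(OC)c(OC)c4)[O+]=C[C@@]23O)cc1OC | intermediate
25 | CNP0422369.4, (7R,7'R,8R,8'S)-3,3',4,4'-tetramethoxy-7,9':7',9-diepoxylignan-8-ol | COc1ccc([C@H]2OC[C@H]3[C@H](c4ccc(OC)c(OC)c4)OC[C@@]23O)cc1OC | target

Total step count: 13. Longest linear sequence: 12 (steps 1–5 and 7–13; step 6 is a one-step side branch).

Steps most likely to fail

1. Step 11, bridgehead hydroxylation. While the free potassium enolate exists, ring A may open by loss of the C7 oxygen, and reclosure would erode the endo configuration at C7. The enolate may also be consumed by addition to the sulfonimine by-product. The fallback sets out from 20 and comes back at 22, and it never lets the enolate accumulate. Compound 20 is deprotonated with LiN(i-Pr)2 in the presence of Me3SiCl (in situ quench, THF, −78 °C) to give the neutral ring-fusion silyl ketene acetal F1. Dimethyldioxirane at low temperature epoxidises this on its convex face (Rubottom oxidation), and silyl migration gives the 8-trimethylsilyloxy lactone F2. HF·pyridine then frees 22.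

2. Step 13, ionic reduction of the lactol. The neighbouring C8 hydroxyl slows ionisation at C9 by induction, so the Lewis acid may instead open a benzylic C–O bond. That would epimerise the endo aryl or over-reduce the benzylic position. The fallback sets out from 22, replaces steps 12 and 13, and comes back at 25 without any Lewis acid. LiAlH4 in THF at 0 °C reduces the lactone to the ring A triol F3, which has a primary C9, a tertiary C8 and a benzylic C7' hydroxyl. TsCl in pyridine sulfonylates the primary hydroxyl selectively to give the C9 monotosylate F4. On warming, the C7' hydroxyl displaces the tosylate at C9 (5-exo-tet etherification), which rebuilds ring B without touching C7' or C7.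

3. Step 10, carbene C–H insertion. The carbene may be diverted into 1,2-hydride migration from C8', attack on one of the electron-rich arenes or dimerisation, or the insertion may proceed with poor endo selectivity. The fallback sets out from 12 and comes back at 20. It makes the C7–C8 bond by enolate acylation and sets C7 by hydride delivery.
   - Compound 12 is silylated (TBSCl, imidazole, DMF) to the tert-butyldimethylsilyl ether F5.
   - The lithium enolate of F5 (LiN(SiMe3)2, 2 equiv., THF, −78 °C) is C-acylated with 1-(3,4-dimethoxybenzoyl)imidazole to the α-veratroyl lactone F6.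
   - Desilylation with HF·pyridine and PPTS-catalysed cyclodehydration give the bicyclic 2-aryl-4,5-dihydrofuran F7, a C7=C8 enol ether conjugated with C9=O.
   - Ionic hydrogenation (Et3SiH, CF3CO2H, CH2Cl2, low temperature) protonates C8 on the only face that gives a cis-fused bicycle.
   - The resulting aryl-stabilised C7 oxocarbenium ion F8 takes hydride from the convex face, which puts H-7 exo and the aryl endo, as in 20.

Further compounds
F1 | step 11 | ring-fusion trimethylsilyl ketene acetal of 20 | COc1ccc([C@H]2OC[C@H]3[C@H](c4ccc(OC)c(OC)c4)OC(O[Si](C)(C)C)=C23)cc1OC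
F2 | step 11 | 8-trimethylsilyloxy furofuranone | COc1ccc([C@H]2OC[C@H]3[C@H](c4ccc(OC)c(OC)c4)OC(=O)[C@@]23O[Si](C)(C)C)cc1OC
F3 | step 13 | ring A triol (C9 primary, C8 tertiary, C7' benzylic hydroxyl) | COc1ccc([C@H]2OC[C@@H]([C@@H](O)c3ccc(OC)c(OC)c3)[C@@]2(O)CO)cc1OC
F4 | step 13 | C9 monotosylate of the triol | COc1ccc([C@H]2OC[C@@H]([C@@H](O)c3ccc(OC)c(OC)c3)[C@@]2(O)COS(=O)(=O)c3ccc(C)cc3)cc1OC
F5 | step 10 | tert-butyldimethylsilyl ether of 12 | O=C1C[C@@H](CO[Si](C)(C)C(C)(C)C)[C@H](c2ccc(OC)c(OC)c2)O1
F6 | step 10 | α-(3,4-dimethoxybenzoyl) lactone (C8 undefined, enolisable) | O=C1C(C(=O)c2ccc(OC)c(OC)c2)[C@@H](CO[Si](C)(C)C(C)(C)C)[C@H](c2ccc(OC)c(OC)c2)O1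
F7 | step 10 | bicyclic 2-aryl-4,5-dihydrofuran fused to ring B (C7=C8) | COc1ccc(C2=C3C(=O)O[C@@H](c4ccc(OC)c(OC)c4)[C@@H]3CO2)cc1OC
F8 | step 10 | C7 oxocarbenium ion of the cis-fused bicycle | COc1ccc(C2=[O+]C[C@H]3[C@H](c4ccc(OC)c(OC)c4)OC(=O)[C@@H]23)cc1OC
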